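The synthesis rests on converting a 2-pyranone into the 1-hydroxypyridin-2-one ring. In the target, N1 bears its own oxygen and is flanked by the C2 carbonyl and the unsubstituted C6–H, the place a ring oxygen occupies in a 5-aryl-4-hydroxy-2-pyranone. Heating pyranone 8 (free O4–H, C3–H and C6–H; PMB-protected hydroxyphenyl at C5) with O-PMB-hydroxylamine should replace O1 by N–OPMB in one operation, forming N1–C6 and N1–C2 with the N–O bond already in place. C3 is then acylated as a β-keto phosphonate, olefination with an auxiliary-derived (R)-trienal completes the tetraenoyl chain, and acid removes both PMB groups last.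

Key step: step 4

Remark: PMB = 4-methoxybenzyl; ring atoms are N1, C2(=O), C3, C4(OH), C5(aryl), C6(H), chain atoms C1'–C12'. C10' is R, which with the (R)-benzyl auxiliary requires the N-butanoyl imide and iodomethane as electrophile (N-propanoyl plus an ethyl halide would give S). The chain is joined at C3 by olefination of a β-keto phosphonate because an O4→C3 shift of a preformed polyenoyl group would compete with Michael addition.

Step 1
Reactants: 1 4-hydroxyphenylacetic acid
Product: 3 2-{4-[(4-methoxybenzyl)oxy]phenyl}acetic acid, via bis-PMB ester 2 (not isolated)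
Conditions: PMBCl (2.3 equiv), K2CO3, KI (cat.), DMF, 60 °C; then aq. NaOH, MeOH, 50 °C; HCl to pH 3, 0 °C
Reagents that add atoms: 4-methoxybenzyl chloride, COc1ccc(CCl)cc1
Why: Williamson alkylation of the phenoxide and the carboxylate, followed by saponification of the PMB ester alone, should free the acid while the base-stable aryl PMB ether stays.

Step 2
Reactants: 3 2-{4-[(4-methoxybenzyl)oxy]phenyl}acetic acid; 4 Meldrum's acid
Product: 6 methyl 4-{4-[(4-methoxybenzyl)oxy]phenyl}-3-oxobutanoate, via acyl Meldrum's acid 5 (not isolated)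
Conditions: DCC, DMAP, CH2Cl2, 0 °C → rt; filter, wash (aq. KHSO4), evaporate; then MeOH, reflux
Reagents that add atoms: methanol, CO
Why: Carbodiimide/DMAP C-acylation of Meldrum's acid and methanolysis of the adduct through its acylketene (the Meldrum's acid route to β-keto esters) should extend the arylacetic acid by CH2CO2Me under conditions that leave the PMB ether alone.

Step 3
Reactants: 6 methyl 4-{4-[(4-methoxybenzyl)oxy]phenyl}-3-oxobutanoate
Product: 8 4-hydroxy-5-{4-[(4-methoxybenzyl)oxy]phenyl}-2H-pyran-2-one, via hydroxymethylene keto ester 7 (not isolated)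
Conditions: LDA (2.2 equiv), THF, −78 → 0 °C; cannulate into HCO2Et (5 equiv), THF, −78 → −20 °C; AcOH; then DBU (1.2 equiv), toluene, 80 °C; aq. citric acid
Reagents that add atoms: ethyl formate, CCOC=O
Why: The β-keto ester dianion should be acylated by the formate at its more basic γ-carbon, here also benzylic (Claisen-type γ-formylation), and the Z-enol oxygen of 7 should then attack the methyl ester in a base-mediated 6-exo-trig lactonisation that ends in the aromatic 4-hydroxy-2-pyranone.

Step 4
Reactants: 8 4-hydroxy-5-{4-[(4-methoxybenzyl)oxy]phenyl}-2H-pyran-2-one; 9 O-(4-methoxybenzyl)hydroxylamine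
Product: 11 4-hydroxy-1-[(4-methoxybenzyl)oxy]-5-{4-[(4-methoxybenzyl)oxy]phenyl}pyridin-2(1H)-one, via ring-opened enaminone acid 10 (not isolated)
Conditions: 9 (free base, 1.5 equiv), pyridine, 90 °C, Ar; aq. citric acid work-up
Reagents that add atoms: none
Why: The nitrogen of 9, an α-effect nucleophile, should add to C6, the unhindered vinylogous-ester carbon of 8, and the C6–O1 bond then breaks to give the ring-opened N-alkoxy enaminone acid 10, which equilibrates with its oxime-ether tautomer. The same nitrogen then attacks the C2 carboxyl carbon and water is lost, so that the aromatic N-alkoxypyridone forms. The closest known reactions are the exchange of 2-pyranones with hydroxylamine to 1-hydroxy-2-pyridones and of 4-hydroxy-2-pyranones with primary amines to 4-hydroxy-2-pyridones, both addition/ring-opening/ring-closure sequences. The single new ring closes by 6-exo-trig attack of N1 on C2, and no stereocentre is formed. The step needs nitrogen and not oxygen in the ring and only one condensation per molecule: the PMB group blocks the oxygen of 9, so neither an O-linked ring nor an isoxazole can form, C6–H is the most electrophilic and least hindered site, and a small excess of 9 in hot pyridine (no strong acid, 10 held as carboxylate) should hold back oxime formation at C4, loss of CO2 from 10 and loss of PMB. O4–H and C3–H come through free for the acylation that follows.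

Step 5
Reactants: 11 4-hydroxy-1-[(4-methoxybenzyl)oxy]-5-{4-[(4-methoxybenzyl)oxy]phenyl}pyridin-2(1H)-one
Product: 13 diethyl [2-(4-hydroxy-1-[(4-methoxybenzyl)oxy]-5-{4-[(4-methoxybenzyl)oxy]phenyl}-2-oxo-1,2-dihydropyridin-3-yl)-2-oxoethyl]phosphonate, via O4-acyl enol ester 12 (not isolated)
Conditions: (EtO)2P(O)CH2CO2H, DCC, DMAP (1.5 equiv), CH2Cl2, 0 °C → rt, then 40 °C; aq. citric acid work-up
Reagents that add atoms: 2-(diethoxyphosphoryl)acetic acid, OC(=O)CP(=O)(OCC)OCC
Why: Steglich esterification of the acidic O4–H followed by DMAP-mediated 1,3-O→C acyl migration (Fries-type rearrangement of a 1,3-dicarbonyl enol ester) should place the saturated phosphonoacetyl group on C3, the only free enol carbon because C5 carries the aryl group.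

Step 6
Reactants: 14 (R)-4-benzyl-1,3-oxazolidin-2-one
Product: 15 (R)-4-benzyl-3-butanoyl-1,3-oxazolidin-2-one
Conditions: n-BuLi, THF, −78 °C; PrCOCl, −78 → 0 °C
Reagents that add atoms: butanoyl chloride, CCCC(Cl)=O
Why: N-acylation of the lithiated oxazolidinone with an acid chloride is the standard entry to the imide needed for auxiliary-controlled alkylation.

Step 7
Reactants: 15 (R)-4-benzyl-3-butanoyl-1,3-oxazolidin-2-one
Product: 16 (R)-4-benzyl-3-[(2R)-2-methylbutanoyl]-1,3-oxazolidin-2-one
Conditions: NaHMDS, THF, −78 °C; MeI, −78 °C; chromatography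
Reagents that add atoms: iodomethane, CI
Why: In this Evans asymmetric alkylation the chelated sodium Z-enolate should be methylated on the face opposite the benzyl group of the (R)-auxiliary, which sets the α-carbon (later C10') as R, and the minor diastereomer should be separable.

Step 8
Reactants: 16 (R)-4-benzyl-3-[(2R)-2-methylbutanoyl]-1,3-oxazolidin-2-one
Product: 17 (R)-2-methylbutan-1-ol
Conditions: LiBH4, H2O (1 equiv), Et2O, 0 °C; aq. NaOH; careful fractional distillation
Reagents that add atoms: none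
Why: Reductive cleavage of the imide with lithium borohydride attacks the exocyclic carbonyl, which should give the primary alcohol without touching the stereocentre and return the auxiliary.

Step 9
Reactants: 17 (R)-2-methylbutan-1-ol
Product: 19 ethyl (2E,4R)-2,4-dimethylhex-2-enoate, via (R)-2-methylbutanal 18 (not isolated)
Conditions: (COCl)2, DMSO, CH2Cl2, −78 °C; Et3N; then Ph3P=C(Me)CO2Et, −78 °C → rt
Reagents that add atoms: ethyl 2-(triphenylphosphoranylidene)propanoate, CCOC(=O)C(C)=P(c1ccccc1)(c1ccccc1)c1ccccc1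
Why: Swern oxidation with the stabilised ylide added to the cold aldehyde solution (one-pot oxidation/Wittig olefination) avoids isolating the volatile, epimerisable aldehyde, and the α-methyl ester ylide should give the E-trisubstituted alkene.

Step 10
Reactants: 19 ethyl (2E,4R)-2,4-dimethylhex-2-enoate
Product: 20 (2E,4R)-2,4-dimethylhex-2-en-1-ol
Conditions: DIBAL-H (2.5 equiv), CH2Cl2, −78 °C; Rochelle salt
Reagents that add atoms: none
Why: DIBAL-H should reduce the enoate in 1,2-fashion to the allylic alcohol without conjugate reduction or change at C4.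

Step 11
Reactants: 20 (2E,4R)-2,4-dimethylhex-2-en-1-ol
Product: 21 (2E,4R)-2,4-dimethylhex-2-enal
Conditions: MnO2 (excess), CH2Cl2, rt
Reagents that add atoms: none
Why: Manganese dioxide oxidises allylic alcohols selectively to enals under neutral conditions, so neither the alkene geometry nor C4 should be disturbed.

Step 12
Reactants: 21 (2E,4R)-2,4-dimethylhex-2-enal
Product: 22 ethyl (2E,4E,6E,8R)-6,8-dimethyldeca-2,4,6-trienoate
Conditions: (EtO)2P(O)CH2CH=CHCO2Et, LiHMDS, THF, −78 °C; then 21, −78 → 0 °C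
Reagents that add atoms: triethyl 4-phosphonocrotonate, CCOC(=O)/C=C/CP(=O)(OCC)OCC
Why: Vinylogous Horner–Wadsworth–Emmons olefination with the preformed lithium phosphonate anion adds four carbons and should form the new C4=C5 bond E, with no free base left to deprotonate C4 of the enal.

Step 13
Reactants: 22 ethyl (2E,4E,6E,8R)-6,8-dimethyldeca-2,4,6-trienoate
Product: 23 (2E,4E,6E,8R)-6,8-dimethyldeca-2,4,6-trien-1-ol
Conditions: DIBAL-H (2.5 equiv), CH2Cl2, −78 °C; Rochelle salt
Reagents that add atoms: none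
Why: 1,2-Reduction of the trienoate with DIBAL-H should give the trienol with the triene intact.

Step 14
Reactants: 23 (2E,4E,6E,8R)-6,8-dimethyldeca-2,4,6-trien-1-ol
Product: 24 (2E,4E,6E,8R)-6,8-dimethyldeca-2,4,6-trienal
Conditions: MnO2 (excess), CH2Cl2, rt, dark; used at once
Reagents that add atoms: none
Why: Allylic oxidation with manganese dioxide should give the all-E trienal under neutral conditions.

Step 15
Reactants: 13 diethyl [2-(4-hydroxy-1-[(4-methoxybenzyl)oxy]-5-{4-[(4-methoxybenzyl)oxy]phenyl}-2-oxo-1,2-dihydropyridin-3-yl)-2-oxoethyl]phosphonate; 24 (2E,4E,6E,8R)-6,8-dimethyldeca-2,4,6-trienal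
Product: 25 4-hydroxy-1-[(4-methoxybenzyl)oxy]-5-{4-[(4-methoxybenzyl)oxy]phenyl}-3-[(2E,4E,6E,8E,10R)-8,10-dimethyldodeca-2,4,6,8-tetraenoyl]pyridin-2(1H)-one
Conditions: KOtBu (2.1 equiv), THF, 0 °C; then 24, 0 °C → rt; cold 0.5 M HCl
Reagents that add atoms: none
Why: The dianion of the β-keto phosphonate (enolate oxygen plus phosphonate carbanion) should undergo Horner–Wadsworth–Emmons olefination with the non-enolisable trienal to form C2'=C3' with E geometry, which completes the tetraenoyl chain at C3.

Step 16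
Reactants: 25 4-hydroxy-1-[(4-methoxybenzyl)oxy]-5-{4-[(4-methoxybenzyl)oxy]phenyl}-3-[(2E,4E,6E,8E,10R)-8,10-dimethyldodeca-2,4,6,8-tetraenoyl]pyridin-2(1H)-one
Product: 26 1,4-dihydroxy-5-(4-hydroxyphenyl)-3-[(2E,4E,6E,8E,10R)-8,10-dimethyldodeca-2,4,6,8-tetraenoyl]pyridin-2(1H)-one
Conditions: TFA–CH2Cl2 (1:4), 1,3,5-trimethoxybenzene (5 equiv), 0 °C, dark
Reagents that add atoms: none
Why: Acidolysis should ionise both PMB–O bonds (aryl ether and N–O-benzyl) to the 4-methoxybenzyl cation, which the trimethoxybenzene traps by Friedel–Crafts alkylation before it can reach the polyene, while the N–O bond itself is not cleaved by acid.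

Compound list
1 | 4-hydroxyphenylacetic acid | OC(=O)Cc1ccc(O)cc1 | starting material
2 | 4-methoxybenzyl 2-{4-[(4-methoxybenzyl)oxy]phenyl}acetate | COc1ccc(COC(=O)Cc2ccc(OCc3ccc(OC)cc3)cc2)cc1 | intermediate
3 | 2-{4-[(4-methoxybenzyl)oxy]phenyl}acetic acid | COc1ccc(COc2ccc(CC(=O)O)cc2)cc1 | intermediate
4 | Meldrum's acid (2,2-dimethyl-1,3-dioxane-4,6-dione) | CC1(C)OC(=O)CC(=O)O1 | starting material
5 | 5-(1-hydroxy-2-{4-[(4-methoxybenzyl)oxy]phenyl}ethylidene)-2,2-dimethyl-1,3-dioxane-4,6-dione | CC1(C)OC(=O)C(=C(O)Cc2ccc(OCc3ccc(OC)cc3)cc2)C(=O)O1 | intermediate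
6 | methyl 4-{4-[(4-methoxybenzyl)oxy]phenyl}-3-oxobutanoate | COC(=O)CC(=O)Cc1ccc(OCc2ccc(OC)cc2)cc1 | intermediate
7 | methyl (4Z)-5-hydroxy-4-{4-[(4-methoxybenzyl)oxy]phenyl}-3-oxopent-4-enoate (enol of the 4-formyl keto ester) | COC(=O)CC(=O)/C(=C\O)c1ccc(OCc2ccc(OC)cc2)cc1 | intermediate
8 | 4-hydroxy-5-{4-[(4-methoxybenzyl)oxy]phenyl}-2H-pyran-2-one | O=c1cc(O)c(-c2ccc(OCc3ccc(OC)cc3)cc2)co1 | intermediate
9 | O-(4-methoxybenzyl)hydroxylamine | NOCc1ccc(OC)cc1 | starting material
10 | (4Z)-5-{[(4-methoxybenzyl)oxy]amino}-4-{4-[(4-methoxybenzyl)oxy]phenyl}-3-oxopent-4-enoic acid | OC(=O)CC(=O)/C(=C\NOCc1ccc(OC)cc1)c1ccc(OCc2ccc(OC)cc2)cc1 | intermediate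
11 | 4-hydroxy-1-[(4-methoxybenzyl)oxy]-5-{4-[(4-methoxybenzyl)oxy]phenyl}pyridin-2(1H)-one | O=c1cc(O)c(-c2ccc(OCc3ccc(OC)cc3)cc2)cn1OCc1ccc(OC)cc1 | intermediate
12 | 1-[(4-methoxybenzyl)oxy]-5-{4-[(4-methoxybenzyl)oxy]phenyl}-2-oxo-1,2-dihydropyridin-4-yl 2-(diethoxyphosphoryl)acetate | CCOP(=O)(CC(=O)Oc1cc(=O)n(OCc2ccc(OC)cc2)cc1-c1ccc(OCc2ccc(OC)cc2)cc1)OCC | intermediate
13 | diethyl [2-(4-hydroxy-1-[(4-methoxybenzyl)oxy]-5-{4-[(4-methoxybenzyl)oxy]phenyl}-2-oxo-1,2-dihydropyridin-3-yl)-2-oxoethyl]phosphonate | CCOP(=O)(CC(=O)c1c(O)c(-c2ccc(OCc3ccc(OC)cc3)cc2)cn(OCc2ccc(OC)cc2)c1=O)OCC | intermediate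
14 | (R)-4-benzyl-1,3-oxazolidin-2-one | O=C1N[C@H](Cc2ccccc2)CO1 | starting material
15 | (R)-4-benzyl-3-butanoyl-1,3-oxazolidin-2-one | CCCC(=O)N1[C@H](Cc2ccccc2)COC1=O | intermediate
16 | (R)-4-benzyl-3-[(2R)-2-methylbutanoyl]-1,3-oxazolidin-2-one | CC[C@@H](C)C(=O)N1[C@H](Cc2ccccc2)COC1=O | intermediate
17 | (R)-2-methylbutan-1-ol | CC[C@@H](C)CO | intermediate
18 | (R)-2-methylbutanal | CC[C@@H](C)C=O | intermediate
19 | ethyl (2E,4R)-2,4-dimethylhex-2-enoate | CC[C@@H](C)/C=C(C)/C(=O)OCC | intermediate
20 | (2E,4R)-2,4-dimethylhex-2-en-1-ol | CC[C@@H](C)/C=C(C)/CO | intermediate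
21 | (2E,4R)-2,4-dimethylhex-2-enal | CC[C@@H](C)/C=C(C)/C=O | intermediate
22 | ethyl (2E,4E,6E,8R)-6,8-dimethyldeca-2,4,6-trienoate | CC[C@@H](C)/C=C(C)/C=C/C=C/C(=O)OCC | intermediate
23 | (2E,4E,6E,8R)-6,8-dimethyldeca-2,4,6-trien-1-ol | CC[C@@H](C)/C=C(C)/C=C/C=C/CO | intermediate
24 | (2E,4E,6E,8R)-6,8-dimethyldeca-2,4,6-trienal | CC[C@@H](C)/C=C(C)/C=C/C=C/C=O | intermediate
25 | 4-hydroxy-1-[(4-methoxybenzyl)oxy]-5-{4-[(4-methoxybenzyl)oxy]phenyl}-3-[(2E,4E,6E,8E,10R)-8,10-dimethyldodeca-2,4,6,8-tetraenoyl]pyridin-2(1H)-one | CC[C@@H](C)/C=C(C)/C=C/C=C/C=C/C(=O)c1c(O)c(-c2ccc(OCc3ccc(OC)cc3)cc2)cn(OCc2ccc(OC)cc2)c1=O | intermediate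
26 | 1,4-dihydroxy-5-(4-hydroxyphenyl)-3-[(2E,4E,6E,8E,10R)-8,10-dimethyldodeca-2,4,6,8-tetraenoyl]pyridin-2(1H)-one | CC[C@@H](C)/C=C(C)/C=C/C=C/C=C/C(=O)c1c(O)c(-c2ccc(O)cc2)cn(O)c1=O | target

Total step count: 16 (core branch steps 1–5, side-chain branch steps 6–14, union and deprotection steps 15–16).
Longest linear sequence: 11 steps (steps 6–16).

Steps most likely to fail

1. Step 4 (key step). Closure of the opened intermediate onto C2 may be slower than loss of CO2 from its β-keto acid, a second molecule of the alkoxyamine may condense at the C4 carbonyl, or the pyranone may be held as its unreactive enolate salt. The fallback sets out from 6 and comes back at 11. Compound 6 would be formylated as in step 3 with the DBU stage left out, and crude 7 would be condensed at its formyl carbon with 9 (EtOH, rt) to give methyl (4Z)-5-{[(4-methoxybenzyl)oxy]amino}-4-{4-[(4-methoxybenzyl)oxy]phenyl}-3-oxopent-4-enoate F1. Heating F1 (xylene, 140 °C) should close the lactam onto the methyl ester with loss of methanol, the known thermal cyclisation of 5-amino-3-oxopent-4-enoates to 4-hydroxy-2-pyridones, and give 11. The ring is then built from an open-chain ester, so neither the pyranone nor a free β-keto acid is involved.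

2. Step 3. Proton transfer from the acidic formylated product to unreacted dianion may stop the conversion early, the dianion may add to the new aldehyde, or formylation may compete at C2. The fallback sets out from 5 and comes back at 8. Crude 5 would be heated with acetone in toluene (110 °C), so that its acylketene is trapped as 2,2-dimethyl-6-{4-[(4-methoxybenzyl)oxy]benzyl}-4H-1,3-dioxin-4-one F2, in which the carbon between the carbonyl groups is masked. The lithium dienolate of F2 (LiHMDS, THF, −78 °C) would be acylated at its γ (benzylic) carbon with ethyl formate to give 6-[(Z)-2-hydroxy-1-{4-[(4-methoxybenzyl)oxy]phenyl}ethenyl]-2,2-dimethyl-4H-1,3-dioxin-4-one F3. Thermolysis of F3 (toluene, 110 °C) expels acetone, and capture of the acylketene by the enol oxygen should give 8.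

3. Step 16. The 4-methoxybenzyl cations or the acid may attack the tetraene (alkylation, E/Z isomerisation, drift at C10'), or the aryl ether may be cleaved incompletely. The fallback sets out from 13 and comes back at 26. Both PMB groups would be removed from 13 first (TFA, 1,3,5-trimethoxybenzene, CH2Cl2, 0 °C) to give diethyl {2-[1,4-dihydroxy-5-(4-hydroxyphenyl)-2-oxo-1,2-dihydropyridin-3-yl]-2-oxoethyl}phosphonate F4. F4 would then be olefinated as its polyanion (KOtBu, 4.2 equiv, THF–DMF, 0 °C → rt) with 24 to give 26 directly, so that the polyene never meets acid.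

Further compounds
F1 | step 4 | methyl (4Z)-5-{[(4-methoxybenzyl)oxy]amino}-4-{4-[(4-methoxybenzyl)oxy]phenyl}-3-oxopent-4-enoate | COC(=O)CC(=O)/C(=C\NOCc1ccc(OC)cc1)c1ccc(OCc2ccc(OC)cc2)cc1
F2 | step 3 | 2,2-dimethyl-6-{4-[(4-methoxybenzyl)oxy]benzyl}-4H-1,3-dioxin-4-one | CC1(C)OC(Cc2ccc(OCc3ccc(OC)cc3)cc2)=CC(=O)O1
F3 | step 3 | 6-[(Z)-2-hydroxy-1-{4-[(4-methoxybenzyl)oxy]phenyl}ethenyl]-2,2-dimethyl-4H-1,3-dioxin-4-one | CC1(C)OC(/C(=C\O)c2ccc(OCc3ccc(OC)cc3)cc2)=CC(=O)O1
F4 | step 16 | diethyl {2-[1,4-dihydroxy-5-(4-hydroxyphenyl)-2-oxo-1,2-dihydropyridin-3-yl]-2-oxoethyl}phosphonate | CCOP(=O)(CC(=O)c1c(O)c(-c2ccc(O)cc2)cn(O)c1=O)OCC
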